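The runs are simulated for an exercise, and the scatter is random.

We read at 8.0 min, so each flask faces one question: how much of its charge can its catalyst turn in that time?

| flask | starting material | reagent | protic impurity | free catalyst | remark | time |
|---|---|---|---|---|---|---|
| grey | 0.050 M | 0.19 M | 0.010 M | 50 µM | run made earlier |  |
| amber | 0.10 M | 0.125 M | 0.010 M | 50 µM | run made earlier |  |
| elm | 0.050 M | 0.125 M | 0.0100 M | 100 µM |  | 8.0 min |
| birch | 0.050 M | 0.125 M | 0.0100 M | 50 µM |  | 8.0 min |

| run | time / s | catalyst intermediate C / % | product / % | starting material / % | catalyst intermediate B / % |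
|---|---|---|---|---|---|
| grey | 10.0 | 0.6 | 1.9 | 89.1 | 0 |
| grey | 25.0 | 0 | 5.2 | 81.8 | 0.6 |
| grey | 40.0 | 0.3 | 7.2 | 76.4 | 0.2 |
| grey | 60.0 | 0 | 10.6 | 69.2 | 1.0 |
| grey | 90.0 | 0 | 16.2 | 63.9 | 0.8 |
| amber | 10.0 | 0 | 1.3 | 92.6 | 0 |
| amber | 25.0 | 0.4 | 2.9 | 88.3 | 0 |
| amber | 40.0 | 0 | 3.4 | 86.2 | 0 |
| amber | 60.0 | 0.1 | 5.7 | 85.2 | 0.2 |
| amber | 90.0 | 0 | 8.0 | 82.0 | 0 |

(readings scatter by 0.5 percentage points)

- on the list of suspects stand: starting material + free catalyst -> catalyst intermediate A; catalyst intermediate A -> catalyst intermediate B; reagent + catalyst intermediate B <-> catalyst intermediate C; catalyst intermediate C <-> catalyst intermediate D; catalyst intermediate D -> by-product + catalyst intermediate E; catalyst intermediate E -> free catalyst + product; starting material + protic impurity -> quenched substrate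
- no earlier run changes the charge of free catalyst; that part of a forecast is a guess

- which of these there is most of at the end, counted by the starting material in it, elm (catalyst intermediate C / product / starting material / catalyst intermediate B)
- which of these there is most of at the end, counted by the starting material in it, birch (catalyst intermediate C / product / starting material / catalyst intermediate B)
- final amount of the leader among these, as a percentage of the starting material charged, in elm
- final amount of the leader among these, as a percentage of the starting material charged, in birch

1. Starting rate. After 90.0 s the grey run holds 16.2 % product and the amber run 8.0 %. Per catalyst these are 1.80 s⁻¹ and 1.78 s⁻¹, a turnover frequency. So birch should start by turning 0.108 min⁻¹ in fractions of its charge.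

2. Slowing so far. In the grey run, the later rate over the earlier reads 1.00, so no slowing shows down to 63.9 % starting material. Birch must go far below that, where no reading shows the rate.

3. Ceiling. The protic impurity takes starting material one to one. Birch and elm can therefore give 80.0 % product.

4. Accumulation. We call the reach the fraction of the charge turned in the time at the unslowed starting rate. Birch has a reach of 86.4 %. Elm, if rate follows catalyst, which is a guess, has 173 %, twice its ceiling. So we put elm at the ceiling. Birch's reach exceeds its ceiling narrowly: its mean rate may fall no lower than 92.6 % of the start. We expect birch to fall short, without naming a figure.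

The forecast has product leading in both flasks, with 79.8 % in elm and 77.5 % in birch, “with some risk from a slowing tail”.

Elm gives 80.0 % product. Birch gives 67.0 %, which is 10 percentage points under the forecast, with 13.0 % starting material left.

    starting material + free catalyst → catalyst intermediate A (k = 340 L mol⁻¹ s⁻¹)
    catalyst intermediate A → catalyst intermediate B (k = 110 s⁻¹)
    reagent + catalyst intermediate B ⇌ catalyst intermediate C (K = 15.0 L mol⁻¹, k = 900 L mol⁻¹ s⁻¹)
    catalyst intermediate C ⇌ catalyst intermediate D (K = 0.150, k = 1600 s⁻¹)
    catalyst intermediate D → by-product + catalyst intermediate E (k = 23.0 s⁻¹)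
    catalyst intermediate E → free catalyst + product (k = 41.0 s⁻¹)
    starting material + protic impurity → quenched substrate (k = 1.10 L mol⁻¹ s⁻¹)

Birch's mean rate was 77.5 % of the starting rate, below the 92.6 % it could afford. At 8.00 min birch's starting material was entering the cycle at 0.0574 min⁻¹, about half of the starting rate. In a further flask, birch with free catalyst cut to 1.2 × 10⁻⁵ M, the reach is 20.7 %, well under the ceiling. That flask gives 18.6 % product.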